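I was to read the spring flask at 2.0 h. The midnight run, with 0.065 mol% of catalyst against the spring flask's 0.13 mol% and otherwise the same charges, had been read at that same time.

the same everywhere: substrate 0.20 M; gas phase 6.4 mM (held); added ligand 0.63 mM
- spring: catalyst 0.13 mol%; the very flask that is asked about, followed so far
- midnight: catalyst 0.065 mol%; run made earlier
- flask: catalyst 0.13 mol%; time 2.0 h

- spring (time / min: product / %, idle adduct / %): 1.33: 0, 0.2; 3.00: 0, 0; 6.00: 0.5, 0; 10.0: 1.1, 1.0
- midnight (time / min: product / %, idle adduct / %): 15.0: 0.7, 0.7; 40.0: 2.9, 1.1; 80.0: 4.3, 1.4; 120: 6.0, 1.9

(each reading ± 0.5 percentage points)

- how much product and idle adduct together there is at 2.0 h, in percent of the substrate charged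
- concentration of dissolved gas in solution at 2.0 h, in percent of saturation

- what is said of product includes idle adduct
- at the start none of the gas is dissolved
- the numbers in the tables scatter with a standard deviation of 0.5 percentage points
- on the list of suspects stand: dissolved gas + product <-> idle adduct; catalyst + added ligand <-> idle complex; gas phase <-> dissolved gas; substrate + dissolved gas + catalyst -> catalyst + product

The spring readings stop at 10.0 min and, at 1.1 % with a scatter of 0.5 percentage points, say little, so I leaned on the midnight run. Its last reading gives the product per catalyst charged, the turnover number at that time: 92.3.

For a floor I put that turnover on the spring loading, which gave 12.0 %, since with the same ligand the larger loading should leave the free share of catalyst no smaller. For a ceiling I took tight binding, where the free share goes inversely as the ligand left over. The charges leave 0.370 mM in the spring flask against 0.500 mM at midnight, a gain of 1.35, so 16.2 %.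

Then the drift: the rates compare at the start, but the spring flask eats its substrate faster, and taking the mean substrate over each run costs a factor 0.969. My bracket, an estimate as good as the single midnight reading under it, was 11.6 % to 15.7 %. It took the dissolved gas as equal in both flasks, and I made no reckoning of my own for the dissolved gas.

The forecast, reasoning that “Doubling the catalyst should at least double the rate”, gave 12.5 % and 85 % of saturation, which put its yield inside my bracket.

The spring flask gave 13.3 %, also inside the bracket, with dissolved gas at 90.6 % of saturation.

    dissolved gas + product ⇌ idle adduct, settled at all times (K = 72.0 L mol⁻¹)
    catalyst + added ligand ⇌ idle complex, settled at all times (K = 3690 L mol⁻¹)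
    gas phase ⇌ dissolved gas, rate k3*(csat - [dissolved gas]) (kL = 27.3 h⁻¹)
    substrate + dissolved gas + catalyst → catalyst + product (k = 1.32 × 10⁵ L² mol⁻² h⁻¹)

Dissolved gas already stood at 89.2 % of saturation by 0.200 h, and 36.8 % of the catalyst charged was free at 1.00 h. The step to product had 9.0 % of its turnover up to 2.0 h behind it at 0.200 h and half by 0.985 h. The spring turnover came to 102, which is 1.11 times the figure read from the midnight run.

The neighbour with 0.33 mol% of catalyst is charged with more catalyst than added ligand, so my tight-binding reckoning gives no ceiling there, but the floor with its drift gives 26.6 %. That neighbour gave 33.1 %.

(All runs stem from a simulated flask from invented constants; the scatter is artificial.)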